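Ring A (C1–OH, C2–H, C3–Br, C4–OH, C5–Br, C6–OAr) is a hydroquinone in which only C4–OH sits between two bromines, so O1 and O4 must differ before halogenation. The route therefore rests on cutting the C3–C4 bond and growing ring A from a squarate-derived four-membered ring. The precursor is a cyclobutenone that bears the ring B aryloxy group on its enone carbon and methoxy plus vinyl on its sp3 carbon. Heating it causes 4π opening and 6π closure. One operation delivers the complete diaryl ether with C4–OH free and C1–O methylated. The free phenols of both rings then steer four brominations, and demethylation finishes the synthesis.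

Key step: step 7

Numbering used: ring A as above. Ring B is C1' (bridging O), C2' (H), C3' (Br), C4' (OH), C5' (Br), C6' (Br).
Assumption: the target is achiral and rotation about the ether bonds is taken as free. Compounds 4, 10 and 11 are racemates, and their single stereocentre does not reach the target.

Step 1
Reactants: 1 bromohydroquinone (2-bromobenzene-1,4-diol)
Product: 2 2-bromo-4-(triisopropylsilyloxy)phenol
Conditions: TIPSCl (1.0 equiv), imidazole, DMF, 0 °C to rt
Reagents that add atoms: triisopropylsilyl chloride, CC(C)[Si](Cl)(C(C)C)C(C)C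
Why: Sterically controlled silylation of a phenol, in which the bulky silyl chloride should take the unhindered C4'–OH while the C1'–OH, shielded by the ortho bromine and the weaker nucleophile, stays free for the ether bridge.

Step 2
Reactants: 3 diisopropyl squarate
Product: 5 3-isopropoxycyclobut-3-ene-1,2-dione, via hydroxycyclobutenone 4 (not isolated)
Conditions: LiAlH(OtBu)3, THF, −78 to 0 °C; then aq HCl, CH2Cl2, rt
Reagents that add atoms: water, O (oxygen exchange only: the hydroxyl of 4 leaves as water and water supplies the new carbonyl oxygen)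
Why: The mild hydride stops at mono-reduction of the squarate, and acid then ionises the allylic hydroxyl of 4 to an alkoxy-stabilised cation whose hydrolysis expels propan-2-ol, the 1,3-carbonyl transposition known for squarate 1,2-adducts.

Step 3
Reactants: 5 3-isopropoxycyclobut-3-ene-1,2-dione
Product: 6 semisquaric acid (3-hydroxycyclobut-3-ene-1,2-dione)
Conditions: aq HCl (2 M), THF, 40 °C; evaporation to dryness
Reagents that add atoms: water, O
Why: Acid hydrolysis of a vinylogous ester by addition–elimination of water at the alkoxy-bearing carbon, with only volatile by-products, so the water-soluble acid is obtained by evaporation.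

Step 4
Reactants: 6 semisquaric acid; 2 2-bromo-4-(triisopropylsilyloxy)phenol
Product: 8 3-[2-bromo-4-(triisopropylsilyloxy)phenoxy]cyclobut-3-ene-1,2-dione, via semisquaric chloride 7 (not isolated)
Conditions: (COCl)2, DMF (cat.), CH2Cl2, 0 °C to rt, volatiles removed at 0 °C; then 2, iPr2NEt, CH2Cl2, −78 to 0 °C
Reagents that add atoms: oxalyl chloride, O=C(Cl)C(=O)Cl (supplies the chlorine of 7; no atom of it remains in 8)
Why: Vilsmeier-type chlorination converts the vinylogous acid into its acid chloride, which acylates the phenol by addition–elimination at temperatures that leave the silyl ether and the aryl bromide untouched.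

Step 5
Reactants: 8 3-[2-bromo-4-(triisopropylsilyloxy)phenoxy]cyclobut-3-ene-1,2-dione; 9 vinylmagnesium bromide
Product: 10 rac-3-[2-bromo-4-(triisopropylsilyloxy)phenoxy]-4-hydroxy-4-vinylcyclobut-2-en-1-one
Conditions: 9 (1.05 equiv, slow addition), THF, −78 °C; sat. aq NH4Cl at −78 °C
Reagents that add atoms: none
Why: Grignard 1,2-addition in which the carbonyl attached to C–OAr is a true ketone and the other is deactivated as a vinylogous ester, so the hard nucleophile should add to the former, as known for 3-alkoxycyclobutenediones, giving the quaternary carbinol as a racemate whose centre is erased in step 7.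

Step 6
Reactants: 10 rac-3-[2-bromo-4-(triisopropylsilyloxy)phenoxy]-4-hydroxy-4-vinylcyclobut-2-en-1-one
Product: 11 rac-3-[2-bromo-4-(triisopropylsilyloxy)phenoxy]-4-methoxy-4-vinylcyclobut-2-en-1-one
Conditions: MeI (excess), Ag2O, 4 Å MS, MeCN, rt, dark
Reagents that add atoms: iodomethane, CI
Why: Purdie methylation etherifies tertiary 4-hydroxycyclobutenones under nearly neutral conditions and so avoids the strong base that could open the ring or expel the aryloxide.

Step 7
Reactants: 11 rac-3-[2-bromo-4-(triisopropylsilyloxy)phenoxy]-4-methoxy-4-vinylcyclobut-2-en-1-one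
Product: 14 3-[2-bromo-4-(triisopropylsilyloxy)phenoxy]-4-methoxyphenol, via dienylketene 12 (not isolated), via cyclohexadienone 13 (not isolated)
Conditions: PhMe (0.01 M, degassed), 110 °C, Ar
Reagents that add atoms: none
Why: Thermal conrotatory 4π opening breaks the bond between the carbonyl carbon and the sp3 carbon; the donor methoxy group rotates outward, so the vinyl group turns inward and the (Z)-dienylketene 12 holds ketene and vinyl on the same side. Ring A then closes by a disrotatory 6π electrocyclisation that joins the ketene carbon (C4) to the vinyl terminus (C3), and dienone 13 enolises irreversibly to the phenol. This is the Moore ring expansion of 4-alkenyl-4-alkoxycyclobutenones, applied here to a 3-aryloxy member. No stereocentre is created and the single one of 11 is destroyed, so racemic material suffices. Connectivity fixes the regiochemistry: the ketene oxygen becomes the free C4–OH, the methylated carbinol oxygen becomes C1–OMe and the aryloxy carbon becomes C6. The selectivity needed is ring closure ahead of capture of the ketene by the phenol being formed, which the inward vinyl group and high dilution should secure.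

Step 8
Reactants: 14 3-[2-bromo-4-(triisopropylsilyloxy)phenoxy]-4-methoxyphenol
Product: 15 3-(2-bromo-4-hydroxyphenoxy)-4-methoxyphenol
Conditions: TBAF, AcOH (1 equiv each), THF, 0 °C
Reagents that add atoms: none
Why: Fluoride-induced cleavage of an aryl silyl ether driven by the strong Si–F bond, with acetic acid keeping the electron-rich phenols protonated and thus less prone to air oxidation.

Step 9
Reactants: 15 3-(2-bromo-4-hydroxyphenoxy)-4-methoxyphenol
Product: 16 2,6-dibromo-4-methoxy-3-(2,3,5-tribromo-4-hydroxyphenoxy)phenol
Conditions: Br2 (4.1 equiv), CH2Cl2–AcOH, 0 °C to rt; aq Na2S2O3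
Reagents that add atoms: bromine, BrBr
Why: Electrophilic aromatic bromination governed by the free phenols, whose para positions are blocked so that C3/C5 and C3'/C5' are the only ortho sites, while C2 (activated only by OMe and flanked by OMe and C3–Br) and C2' (activated only by the bridging oxygen) are far less reactive and four equivalents should stop at the pentabromide.

Step 10
Reactants: 16 2,6-dibromo-4-methoxy-3-(2,3,5-tribromo-4-hydroxyphenoxy)phenol
Product: 17 3,5-dibromo-2-(2,3,5-tribromo-4-hydroxyphenoxy)benzene-1,4-diol (CNP0084224.0)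
Conditions: BBr3 (4 equiv), CH2Cl2, −78 °C to rt, Ar; then H2O containing Na2S2O4
Reagents that add atoms: none
Why: Lewis-acid ether cleavage in which BBr3 binds the methoxy oxygen and bromide attacks the methyl group in an SN2 step, a standard demethylation of polybrominated diaryl ethers that spares the diaryl ether bond and the aryl bromides.

Compound list
1 | bromohydroquinone (2-bromobenzene-1,4-diol) | Oc1ccc(O)c(Br)c1 | starting material
2 | 2-bromo-4-(triisopropylsilyloxy)phenol | Oc1ccc(O[Si](C(C)C)(C(C)C)C(C)C)cc1Br | intermediate
3 | diisopropyl squarate | CC(C)OC1=C(OC(C)C)C(=O)C1=O | starting material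
4 | rac-4-hydroxy-2,3-diisopropoxycyclobut-2-en-1-one (formed in situ) | CC(C)OC1=C(OC(C)C)C(O)C1=O | intermediate
5 | 3-isopropoxycyclobut-3-ene-1,2-dione | CC(C)OC1=CC(=O)C1=O | intermediate
6 | semisquaric acid (3-hydroxycyclobut-3-ene-1,2-dione) | OC1=CC(=O)C1=O | intermediate
7 | semisquaric chloride (3-chlorocyclobut-3-ene-1,2-dione, formed in situ) | ClC1=CC(=O)C1=O | intermediate
8 | 3-[2-bromo-4-(triisopropylsilyloxy)phenoxy]cyclobut-3-ene-1,2-dione | O=C1C=C(Oc2ccc(O[Si](C(C)C)(C(C)C)C(C)C)cc2Br)C1=O | intermediate
9 | vinylmagnesium bromide | C=C[Mg]Br | starting material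
10 | rac-3-[2-bromo-4-(triisopropylsilyloxy)phenoxy]-4-hydroxy-4-vinylcyclobut-2-en-1-one | C=CC1(O)C(=O)C=C1Oc1ccc(O[Si](C(C)C)(C(C)C)C(C)C)cc1Br | intermediate
11 | rac-3-[2-bromo-4-(triisopropylsilyloxy)phenoxy]-4-methoxy-4-vinylcyclobut-2-en-1-one | C=CC1(OC)C(=O)C=C1Oc1ccc(O[Si](C(C)C)(C(C)C)C(C)C)cc1Br | intermediate
12 | (3Z)-3-[2-bromo-4-(triisopropylsilyloxy)phenoxy]-4-methoxyhexa-1,3,5-trien-1-one (dienylketene, formed in situ) | C=C/C(OC)=C(Oc1ccc(O[Si](C(C)C)(C(C)C)C(C)C)cc1Br)\C=C=O | intermediate
13 | 3-[2-bromo-4-(triisopropylsilyloxy)phenoxy]-4-methoxycyclohexa-2,4-dien-1-one (formed in situ) | O=C1CC=C(OC)C(Oc2ccc(O[Si](C(C)C)(C(C)C)C(C)C)cc2Br)=C1 | intermediate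
14 | 3-[2-bromo-4-(triisopropylsilyloxy)phenoxy]-4-methoxyphenol | COc1ccc(O)cc1Oc1ccc(O[Si](C(C)C)(C(C)C)C(C)C)cc1Br | intermediate
15 | 3-(2-bromo-4-hydroxyphenoxy)-4-methoxyphenol | COc1ccc(O)cc1Oc1ccc(O)cc1Br | intermediate
16 | 2,6-dibromo-4-methoxy-3-(2,3,5-tribromo-4-hydroxyphenoxy)phenol | COc1cc(Br)c(O)c(Br)c1Oc1cc(Br)c(O)c(Br)c1Br | intermediate
17 | 3,5-dibromo-2-(2,3,5-tribromo-4-hydroxyphenoxy)benzene-1,4-diol | Oc1cc(Br)c(O)c(Br)c1Oc1cc(Br)c(O)c(Br)c1Br | target

Total step count: 10. Longest linear sequence: 9 (steps 2 to 10, from 3).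

Steps most likely to fail

Step 5. The Grignard reagent may displace the aryloxide by conjugate addition–elimination, or it may attack the vinylogous ester carbonyl. The fallback sets out from 5 and comes back at 11, and it also makes steps 3 and 4 unnecessary. The order of events is inverted so that no carbanion meets an aryl ester.
- Vinylmagnesium bromide 9 would be added at −78 °C to the robust isopropyl ester 5 to give rac-4-hydroxy-3-isopropoxy-4-vinylcyclobut-2-en-1-one F1.
- MeI/Ag2O would then give rac-3-isopropoxy-4-methoxy-4-vinylcyclobut-2-en-1-one F2.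
- Dilute aqueous HCl in THF would hydrolyse the vinylogous ester to rac-3-hydroxy-4-methoxy-4-vinylcyclobut-2-en-1-one F3. This is the enol of a symmetrical cyclobutane-1,3-dione, so its activation raises no regiochemical question.
- Oxalyl chloride with catalytic DMF would give rac-3-chloro-4-methoxy-4-vinylcyclobut-2-en-1-one F4.
- Phenol 2 with iPr2NEt would replace the chloride by addition–elimination to reach 11.

Step 7. The ketene may be intercepted by the phenol as it forms, or it may oligomerise before the 6π closure. The fallback sets out from 2 and comes back at 14. Ring A is bought instead of built, and the ether bond is made by a Chan–Lam coupling.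
- Phenol 2 and commercial (5-formyl-2-methoxyphenyl)boronic acid would be coupled with Cu(OAc)2, pyridine and 4 Å MS in CH2Cl2 under air, conditions that leave the aryl bromide alone. This would give 3-[2-bromo-4-(triisopropylsilyloxy)phenoxy]-4-methoxybenzaldehyde F5.
- Baeyer–Villiger oxidation with mCPBA, in which the electron-rich aryl group migrates, would give 3-[2-bromo-4-(triisopropylsilyloxy)phenoxy]-4-methoxyphenyl formate F6.
- Methanolysis with Et3N in MeOH would release 14.

Step 9. Bromine may oxidise the electron-rich ring A, or the reaction may stall before the crowded positions C5 and C5' are filled while two activated rings compete. The fallback sets out from 14 and comes back at 16. The rings are halogenated one at a time, with the silyl group serving as a switch.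
- With ring B still silylated, NBS (2 equiv, CH2Cl2, 0 °C) should act only on the free phenol of ring A to give 2,6-dibromo-3-[2-bromo-4-(triisopropylsilyloxy)phenoxy]-4-methoxyphenol F7.
- TBAF/AcOH would then unmask ring B to give 2,6-dibromo-3-(2-bromo-4-hydroxyphenoxy)-4-methoxyphenol F8.
- Br2 (2 equiv) would brominate only ring B, because ring A is by then deactivated, and this delivers 16.

Further compounds
F1 | step 5 | rac-4-hydroxy-3-isopropoxy-4-vinylcyclobut-2-en-1-one | C=CC1(O)C(=O)C=C1OC(C)C
F2 | step 5 | rac-3-isopropoxy-4-methoxy-4-vinylcyclobut-2-en-1-one | C=CC1(OC)C(=O)C=C1OC(C)C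
F3 | step 5 | rac-3-hydroxy-4-methoxy-4-vinylcyclobut-2-en-1-one | C=CC1(OC)C(=O)C=C1O
F4 | step 5 | rac-3-chloro-4-methoxy-4-vinylcyclobut-2-en-1-one | C=CC1(OC)C(=O)C=C1Cl
F5 | step 7 | 3-[2-bromo-4-(triisopropylsilyloxy)phenoxy]-4-methoxybenzaldehyde | COc1ccc(C=O)cc1Oc1ccc(O[Si](C(C)C)(C(C)C)C(C)C)cc1Br
F6 | step 7 | 3-[2-bromo-4-(triisopropylsilyloxy)phenoxy]-4-methoxyphenyl formate | COc1ccc(OC=O)cc1Oc1ccc(O[Si](C(C)C)(C(C)C)C(C)C)cc1Br
F7 | step 9 | 2,6-dibromo-3-[2-bromo-4-(triisopropylsilyloxy)phenoxy]-4-methoxyphenol | COc1cc(Br)c(O)c(Br)c1Oc1ccc(O[Si](C(C)C)(C(C)C)C(C)C)cc1Br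
F8 | step 9 | 2,6-dibromo-3-(2-bromo-4-hydroxyphenoxy)-4-methoxyphenol | COc1cc(Br)c(O)c(Br)c1Oc1ccc(O)cc1Br
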